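**Retrosynthetic overview**

1. Target 18 ⇐ selective angeloylation of the only secondary hydroxyl of triol 15.
2. 15 ⇐ singlet-oxygen ene reaction (C11–O bond, Δ6) on isopropylidene enone diol 13 ⇐ α-face dihydroxylation of dienone 12 ⇐ aldol condensation of octalone 7 with acetone.
3. Ring A ⇐ ring-closing metathesis of butenyl/isopropenyl cyclohexanone 6 (gives Δ3 and keeps C15).
4. 6 ⇐ cyclobutane cleavage of pinane ketone 3, which unveils ring B with the C8 ketone already in place.
5. 3 ⇐ light-driven decarboxylative radical conjugate addition of pent-4-enoic acid to (+)-verbenone (C1–C10 bond, quaternary C10). Ring B is carried in verbenone; ring A is formed second.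

Assumption: eudesmane numbering is used for positions (C8 ketone, C10 angular methyl carbon, C11 carbinol carbon), and (1R,5R)-(+)-verbenone is bought in high enantiomeric purity.

**Route**

Step 1
Reactants: 1 (1R,5R)-(+)-verbenone; 2 pent-4-enoic acid
Product: 3 (1R,4R,5R)-4-(but-3-en-1-yl)-4,6,6-trimethylbicyclo[3.1.1]heptan-2-one
Conditions: 2 (3 equiv), 9-mesitylacridine (10 mol %), Cu(MeCN)4BF4 (5 mol %), CH2Cl2, 400 nm LED, 25 °C
Reagents that add atoms: none
Why: Proposed new method: the excited acridine–acid hydrogen-bonded complex undergoes proton-coupled electron transfer and loses CO2 to give the nucleophilic but-3-enyl radical, which adds to the enone β-carbon from the face anti to the gem-dimethyl bridge (the face cuprates use), and the α-keto radical is returned to the ketone by hydrogen/electron back-transfer from the acridinyl radical relayed by copper, so the quaternary C10 centre is set by the pinane skeleton; the closest known reaction type is the acridine-photocatalysed decarboxylative Giese addition to unhindered Michael acceptors, not yet shown on a β,β-disubstituted bicyclic enone.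

Step 2
Reactants: 3 (1R,4R,5R)-4-(but-3-en-1-yl)-4,6,6-trimethylbicyclo[3.1.1]heptan-2-one
Product: 6 (3R,4S)-3-(but-3-en-1-yl)-3-methyl-4-(prop-1-en-2-yl)cyclohexan-1-one, via iodo silyl enol ether 4 (not isolated), via isopropenyl silyl enol ether 5 (not isolated)
Conditions: Me3SiI (1.3 equiv), CH2Cl2, −20 → 0 °C; DBU (3 equiv), 0 → 25 °C; 1 M HCl, THF, 0 °C
Reagents that add atoms: none
Why: O-silylation triggers heterolysis of the strained cyclobutane bond α to the carbonyl (acid-mediated cyclobutane cleavage of nopinone-type ketones), giving a tertiary iodide that DBU eliminates by E2 toward the methyl groups because the ring methine is shielded by the adjacent quaternary carbon, and no stereocentre is touched.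

Step 3
Reactants: 6 (3R,4S)-3-(but-3-en-1-yl)-3-methyl-4-(prop-1-en-2-yl)cyclohexan-1-one
Product: 7 (4aR,8aR)-5,8a-dimethyl-3,4,4a,7,8,8a-hexahydronaphthalen-2(1H)-one
Conditions: second-generation Grubbs catalyst RuCl2(=CHPh)(H2IMes)(PCy3) (3 mol %), CH2Cl2 (0.01 M), 40 °C
Reagents that add atoms: none
Why: Ring-closing metathesis of the monosubstituted and 1,1-disubstituted olefins closes ring A as the trisubstituted Δ3 alkene and expels the surplus methylene as ethylene, the trans ring fusion following from the trans butenyl/isopropenyl relationship fixed in step 1.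

Step 4
Reactants: 7 (4aR,8aR)-5,8a-dimethyl-3,4,4a,7,8,8a-hexahydronaphthalen-2(1H)-one; 8 acetone
Product: 12 (4aR,8aR)-5,8a-dimethyl-3-(propan-2-ylidene)-3,4,4a,7,8,8a-hexahydronaphthalen-2(1H)-one, via lithium enolate 9 (not isolated), via lithium aldolate 10 (not isolated), via mesylate 11 (not isolated)
Conditions: LiN(iPr)2 (1.1 equiv), THF, −78 °C; 8 (1.5 equiv), −78 °C; MsCl (2 equiv), Et3N (5 equiv), −78 → 25 °C
Reagents that add atoms: none
Why: Kinetic deprotonation occurs at C7 because C9 is neopentylic, the enolate adds to acetone (crossed aldol), and mesylation with E1cB elimination gives the conjugated isopropylidene ketone (aldol condensation), erasing the transient C7 stereocentre.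

Step 5
Reactants: 12 (4aR,8aR)-5,8a-dimethyl-3-(propan-2-ylidene)-3,4,4a,7,8,8a-hexahydronaphthalen-2(1H)-one
Product: 13 (4aR,5S,6R,8aR)-5,6-dihydroxy-5,8a-dimethyl-3-(propan-2-ylidene)octahydronaphthalen-2(1H)-one
Conditions: OsO4 (4 mol %), NMO (1.5 equiv), acetone–H2O 4:1, 25 °C
Reagents that add atoms: osmium tetroxide O=[Os](=O)(=O)=O; N-methylmorpholine N-oxide C[N+]1([O-])CCOCC1; water O
Why: Upjohn dihydroxylation adds suprafacially to the electron-rich Δ3 olefin (the tetrasubstituted enone olefin is inert) from the α face opposite the axial C10 methyl, setting C3 (R) and C4 (S) as the cis 3α,4α-diol.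

Step 6
Reactants: 13 (4aR,5S,6R,8aR)-5,6-dihydroxy-5,8a-dimethyl-3-(propan-2-ylidene)octahydronaphthalen-2(1H)-one
Product: 15 (4aR,5S,6R,8aR)-5,6-dihydroxy-3-(2-hydroxypropan-2-yl)-5,8a-dimethyl-4a,5,6,7,8,8a-hexahydronaphthalen-2(1H)-one, via hydroperoxide 14 (not isolated)
Conditions: O2, tetraphenylporphyrin (0.5 mol %), CH2Cl2, white LED, 0 °C; PPh3 (1.2 equiv), 0 → 25 °C
Reagents that add atoms: dioxygen O=O
Why: Schenck ene reaction of the s-cis-locked isopropylidene enone proceeds with geminal selectivity, bonding oxygen to C11 and removing an allylic hydrogen from C6 so the olefin moves to C6=C7 in conjugation, and PPh3 reduces the tertiary hydroperoxide to the alcohol without touching any stereocentre.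

Step 7
Reactants: 15 (4aR,5S,6R,8aR)-5,6-dihydroxy-3-(2-hydroxypropan-2-yl)-5,8a-dimethyl-4a,5,6,7,8,8a-hexahydronaphthalen-2(1H)-one; 16 angelic acid
Product: 18 (4aR,5S,6R,8aR)-5-hydroxy-3-(2-hydroxypropan-2-yl)-5,8a-dimethyl-2-oxo-1,2,4a,5,6,7,8,8a-octahydronaphthalen-6-yl (2Z)-2-methylbut-2-enoate, via mixed anhydride 17 (not isolated)
Conditions: 16 (3 equiv), 2,4,6-trichlorobenzoyl chloride (3 equiv), Et3N (6 equiv), toluene, 25 °C; then 15, 75 °C
Reagents that add atoms: none
Why: Yamaguchi esterification acylates only the secondary 3α-hydroxyl (the other two hydroxyls are tertiary), and leaving out nucleophilic catalysts keeps the (Z)-angelate from isomerising to the tiglate.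

**Compound list**

1 | (1R,5R)-(+)-verbenone, (1R,5R)-4,6,6-trimethylbicyclo[3.1.1]hept-3-en-2-one | CC1=CC(=O)[C@@H]2C[C@H]1C2(C)C | starting material
2 | pent-4-enoic acid | C=CCCC(=O)O | starting material
3 | (1R,4R,5R)-4-(but-3-en-1-yl)-4,6,6-trimethylbicyclo[3.1.1]heptan-2-one | C=CCC[C@]1(C)CC(=O)[C@@H]2C[C@H]1C2(C)C | intermediate
4 | {[(4R,5R)-5-(but-3-en-1-yl)-4-(2-iodopropan-2-yl)-5-methylcyclohex-1-en-1-yl]oxy}trimethylsilane | C=CCC[C@]1(C)CC(O[Si](C)(C)C)=CC[C@H]1C(C)(C)I | intermediate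
5 | {[(4S,5R)-5-(but-3-en-1-yl)-5-methyl-4-(prop-1-en-2-yl)cyclohex-1-en-1-yl]oxy}trimethylsilane | C=CCC[C@]1(C)CC(O[Si](C)(C)C)=CC[C@H]1C(C)=C | intermediate
6 | (3R,4S)-3-(but-3-en-1-yl)-3-methyl-4-(prop-1-en-2-yl)cyclohexan-1-one | C=CCC[C@]1(C)CC(=O)CC[C@H]1C(C)=C | intermediate
7 | (4aR,8aR)-5,8a-dimethyl-3,4,4a,7,8,8a-hexahydronaphthalen-2(1H)-one | CC1=CCC[C@]2(C)CC(=O)CC[C@@H]12 | intermediate
8 | acetone | CC(C)=O | starting material
9 | lithium (4aR,8aR)-5,8a-dimethyl-1,4,4a,7,8,8a-hexahydronaphthalen-2-olate | CC1=CCC[C@]2(C)CC(O[Li])=CC[C@@H]12 | intermediate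
10 | lithium alkoxide of (3S,4aR,8aR)-3-(2-hydroxypropan-2-yl)-5,8a-dimethyl-3,4,4a,7,8,8a-hexahydronaphthalen-2(1H)-one (kinetic axial-attack epimer) | CC1=CCC[C@]2(C)CC(=O)[C@H](C(C)(C)O[Li])C[C@@H]12 | intermediate
11 | 2-[(3S,4aR,8aR)-5,8a-dimethyl-2-oxo-3,4,4a,7,8,8a-hexahydro-1H-naphthalen-3-yl]propan-2-yl methanesulfonate | CC1=CCC[C@]2(C)CC(=O)[C@H](C(C)(C)OS(C)(=O)=O)C[C@@H]12 | intermediate
12 | (4aR,8aR)-5,8a-dimethyl-3-(propan-2-ylidene)-3,4,4a,7,8,8a-hexahydronaphthalen-2(1H)-one (eudesma-3,7(11)-dien-8-one) | CC1=CCC[C@]2(C)CC(=O)C(=C(C)C)C[C@@H]12 | intermediate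
13 | (4aR,5S,6R,8aR)-5,6-dihydroxy-5,8a-dimethyl-3-(propan-2-ylidene)octahydronaphthalen-2(1H)-one (3α,4α-dihydroxyeudesm-7(11)-en-8-one) | O[C@@H]1CC[C@]2(C)CC(=O)C(=C(C)C)C[C@H]2[C@]1(C)O | intermediate
14 | (4aR,5S,6R,8aR)-3-(2-hydroperoxypropan-2-yl)-5,6-dihydroxy-5,8a-dimethyl-4a,5,6,7,8,8a-hexahydronaphthalen-2(1H)-one | O[C@@H]1CC[C@]2(C)CC(=O)C(C(C)(C)OO)=C[C@H]2[C@]1(C)O | intermediate
15 | (4aR,5S,6R,8aR)-5,6-dihydroxy-3-(2-hydroxypropan-2-yl)-5,8a-dimethyl-4a,5,6,7,8,8a-hexahydronaphthalen-2(1H)-one | O[C@@H]1CC[C@]2(C)CC(=O)C(C(C)(C)O)=C[C@H]2[C@]1(C)O | intermediate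
16 | angelic acid, (2Z)-2-methylbut-2-enoic acid | C/C=C(/C)C(=O)O | starting material
17 | (2Z)-2-methylbut-2-enoic 2,4,6-trichlorobenzoic anhydride | C/C=C(/C)C(=O)OC(=O)c1c(Cl)cc(Cl)cc1Cl | intermediate
18 | (4aR,5S,6R,8aR)-5-hydroxy-3-(2-hydroxypropan-2-yl)-5,8a-dimethyl-2-oxo-1,2,4a,5,6,7,8,8a-octahydronaphthalen-6-yl (2Z)-2-methylbut-2-enoate (3α-angeloyloxy-4α,11-dihydroxyeudesm-6-en-8-one) | C/C=C(/C)C(=O)O[C@@H]1CC[C@]2(C)CC(=O)C(C(C)(C)O)=C[C@H]2[C@]1(C)O | target

**Step count and risk**

Total steps: 7. Longest linear sequence: 7 steps (1 → 18).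

Steps most likely to fail:

Step 1 (the proposed new step). The primary radical may be quenched by hydrogen transfer before it adds to the hindered β,β-disubstituted β-carbon. The fallback is known organocopper chemistry and sets out from 1. But-3-enylmagnesium bromide with CuBr·SMe2 and Me3SiCl in THF (−78 → −30 °C) adds 1,4 from the same face and gives the trimethylsilyl enol ether of 3 F1. Brief treatment with 1 M HCl hydrolyses it, and the route is rejoined at 3.

Step 2. Adventitious HI can add to the terminal olefin, and the one-flask elimination can give some isopropylidene isomer. The fallback sets out from 3 and separates cleavage from olefin formation under protic conditions that are much less prone to add to a monosubstituted alkene. Dry HCl in acetic acid at 25 °C opens the cyclobutane to (3R,4R)-3-(but-3-en-1-yl)-4-(2-chloropropan-2-yl)-3-methylcyclohexan-1-one F2, which is isolated and purified. Dehydrochlorination with NaOAc in acetic acid at 100 °C then gives the isopropenyl ketone, and the route is rejoined at 6.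

Step 6. Hydrogen abstraction from the C11 methyls (giving the 7-hydroperoxide with an isopropenyl group) can compete with the wanted geminal pathway. The fallback sets out from 7 and builds the C11 carbinol from the acetone carbonyl, with no oxygen ene chemistry. LiN(iPr)2 then acetone at −78 °C with an acetic acid quench gives (3S,4aR,8aR)-3-(2-hydroxypropan-2-yl)-5,8a-dimethyl-3,4,4a,7,8,8a-hexahydronaphthalen-2(1H)-one F3. Dehydrogenation with 2-iodoxybenzoic acid in DMSO at 70 °C can only occur toward C6, since C10 is quaternary, and gives (4aR,8aR)-3-(2-hydroxypropan-2-yl)-5,8a-dimethyl-4a,7,8,8a-tetrahydronaphthalen-2(1H)-one F4. OsO4/NMO dihydroxylation of its Δ3 olefin from the α face rejoins the route at 15.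

**Further compounds**

F1 | step 1 | trimethylsilyl enol ether of 3, {[4-(but-3-en-1-yl)-4,6,6-trimethylbicyclo[3.1.1]hept-2-en-2-yl]oxy}trimethylsilane (configuration as in 3) | C=CCC[C@]1(C)C=C(O[Si](C)(C)C)[C@@H]2C[C@H]1C2(C)C
F2 | step 2 | (3R,4R)-3-(but-3-en-1-yl)-4-(2-chloropropan-2-yl)-3-methylcyclohexan-1-one | C=CCC[C@]1(C)CC(=O)CC[C@H]1C(C)(C)Cl
F3 | step 6 | (3S,4aR,8aR)-3-(2-hydroxypropan-2-yl)-5,8a-dimethyl-3,4,4a,7,8,8a-hexahydronaphthalen-2(1H)-one | CC1=CCC[C@]2(C)CC(=O)[C@H](C(C)(C)O)C[C@@H]12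
F4 | step 6 | (4aR,8aR)-3-(2-hydroxypropan-2-yl)-5,8a-dimethyl-4a,7,8,8a-tetrahydronaphthalen-2(1H)-one | CC1=CCC[C@]2(C)CC(=O)C(C(C)(C)O)=C[C@@H]12
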